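**Plan**

- Retrosynthesis: the three silyl ethers come off last. The C2–O and O–C1'' bonds of the aryl ether and the O1–C2 bond of ring C are then cut together, giving an o-hydroxyaryl 1,3-diketone and H2O2. The diketone is cut between C3 and the ring B ketone, and the C8–prenyl bond is cut last.
- Enabling feature: the C2–O–C1'' aryl ether links C2 of pyranone ring C to the ipso carbon C1'' of the 4-hydroxyphenyl ring B. The target is therefore 8-prenylapigenin with one oxygen inserted into the C2–aryl bond, which an aryl shift from C2 to a peroxide oxygen can install.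
- Forward order: ring A is bought as phloroacetophenone, C-prenylated and bis-silylated. Ring B is attached as a 4-silyloxybenzoyl group. Ring C closes in the oxidative key step, which also moves ring B from carbon to oxygen.
- Stereochemistry: the target has no stereocentre. C2 of the hemiketal and hydroperoxide intermediates is racemic and becomes trigonal.

Key step: step 6

Assumption: chromone numbering (O1, C2 to C8a; ring B C1'' to C6'') is used throughout, and structures drawn as 1,3-diketones stand for their enol and ring-closed hemiketal tautomers.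

**Step 1**
Reactants: 1 2,4,6-trihydroxyacetophenone; 2 1-bromo-3-methylbut-2-ene (prenyl bromide)
Product: 3 1-[2,4,6-trihydroxy-3-(3-methylbut-2-enyl)phenyl]ethanone
Conditions: 2 (0.9 equiv), 10% aq. KOH, 0 °C
Reagents that add atoms: prenyl bromide 2, CC(C)=CCBr
Why: Aqueous alkali turns phloroacetophenone into an ambident phenoxide that the allylic bromide alkylates at ring carbon (C-prenylation of a phloroglucinol, a Friedel–Crafts-type alkylation through the dienolate), and the slight deficit of bromide should hold back a second prenylation.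

**Step 2**
Reactants: 3 1-[2,4,6-trihydroxy-3-(3-methylbut-2-enyl)phenyl]ethanone; 4 triisopropylsilyl chloride
Product: 5 1-[2-hydroxy-3-(3-methylbut-2-enyl)-4,6-bis(triisopropylsilyloxy)phenyl]ethanone
Conditions: TIPSCl (2.1 equiv), imidazole, DMF, 0 °C to rt
Reagents that add atoms: triisopropylsilyl chloride 4, CC(C)[Si](Cl)(C(C)C)C(C)C
Why: Imidazole-promoted silyl ether formation should take the C4 hydroxyl and the less hindered ortho hydroxyl, because the C2 hydroxyl is buttressed between prenyl and acetyl and held in the hydrogen bond to the ketone, the pattern known from partial alkylation of C-alkylated phloroacetophenones.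

**Step 3**
Reactants: 6 4-hydroxybenzoic acid; 7 tert-butyldimethylsilyl chloride
Product: 8 tert-butyldimethylsilyl 4-(tert-butyldimethylsilyloxy)benzoate
Conditions: TBSCl (2.2 equiv), imidazole, DMF, rt; non-aqueous work-up
Reagents that add atoms: tert-butyldimethylsilyl chloride 7, CC(C)(C)[Si](C)(C)Cl
Why: Imidazole-promoted silylation converts both the phenol and the carboxylic acid, and the resulting silyl ester serves directly as the acid chloride precursor.

**Step 4**
Reactants: 8 tert-butyldimethylsilyl 4-(tert-butyldimethylsilyloxy)benzoate; 9 oxalyl chloride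
Product: 10 4-(tert-butyldimethylsilyloxy)benzoyl chloride
Conditions: (COCl)2 (1.2 equiv), DMF (cat.), CH2Cl2, 0 °C to rt
Reagents that add atoms: oxalyl chloride 9, O=C(Cl)C(=O)Cl
Why: Silyl esters react with the chloroiminium salt from oxalyl chloride and DMF (Vilsmeier-type activation) to give acid chlorides under neutral conditions, the silyl group leaving as its chloride, so the aryl silyl ether meets no HCl.

**Step 5**
Reactants: 5 1-[2-hydroxy-3-(3-methylbut-2-enyl)-4,6-bis(triisopropylsilyloxy)phenyl]ethanone; 10 4-(tert-butyldimethylsilyloxy)benzoyl chloride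
Product: 11 1-[2-hydroxy-3-(3-methylbut-2-enyl)-4,6-bis(triisopropylsilyloxy)phenyl]-3-[4-(tert-butyldimethylsilyloxy)phenyl]propane-1,3-dione
Conditions: LiN(SiMe3)2 (3.1 equiv), THF, −78 °C; then 10 (1.05 equiv), −78 °C to rt
Reagents that add atoms: none
Why: Direct C-acylation of the lithium phenoxide–enolate dianion with an aroyl chloride (a one-flask variant of the Baker–Venkataraman route to o-hydroxydibenzoylmethanes) should give the diketone, the third equivalent of base absorbing its acidic proton, while the bulky triisopropylsilyl ethers resist oxygen-to-oxygen silyl transfer to the enolate.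

**Step 6**
Reactants: 11 1-[2-hydroxy-3-(3-methylbut-2-enyl)-4,6-bis(triisopropylsilyloxy)phenyl]-3-[4-(tert-butyldimethylsilyloxy)phenyl]propane-1,3-dione; 12 hydrogen peroxide
Product: 15 2-[4-(tert-butyldimethylsilyloxy)phenoxy]-8-(3-methylbut-2-enyl)-5,7-bis(triisopropylsilyloxy)chromen-4-one, via 2-hydroxyflavanone hemiketal 13 (not isolated), via 2-hydroperoxyflavanone 14 (not isolated)
Conditions: H2O2 (anhydrous, ca. 2 M in Et2O, 4 equiv), (±)-10-camphorsulfonic acid (0.2 equiv), 4 Å MS, CH2Cl2, 0 °C to rt
Reagents that add atoms: hydrogen peroxide 12, OO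
Why: Proposed new method: diketone 11 should close to hemiketal 13 by 6-exo-trig addition of the C8a hydroxyl to the ring B ketone carbon (bond O1–C2, ring C), a form favoured because the silyloxy group flanking the other ketone twists the open enol out of conjugation, and CSA should ionise 13 to a C2 oxocarbenium ion that H2O2 captures as hydroperoxy ketal 14. Protonation of the terminal peroxide oxygen and loss of water are then expected to drive a 1,2-shift of the 4-silyloxyphenyl group from C2 to oxygen with assistance from the O1 lone pair, and the C2 cation now flanked by two oxygens loses a C3 proton, so that bonds C2–O and O–C1'' form and ring C stays closed as the chromone. The closest known reaction types are the acid-catalysed Hock rearrangement of benzylic hydroperoxides, the Criegee rearrangement of ketal hydroperoxides and the acid-mediated Dakin or Baeyer–Villiger oxidation of electron-rich aryl ketones by H2O2, while CSA-catalysed perhydrolysis of ketones to geminal hydroperoxides supports the first stage. No stereocentre is set, because C2 of 13 and 14 is racemic and ends trigonal. The step needs aryl over C3 migration, which the far higher migratory aptitude of a para-oxygenated aryl group over a methylene next to a ketone should secure, peroxide attack at C2 and not C4, which the cationic character of C2 and the shielding of the C4 carbonyl by the peri silyloxy group should secure, and an untouched prenyl alkene, which H2O2 without a peracid does not epoxidise. The sieves take up the two equivalents of water so that C2 of 15, a ketene acetal carbon, is not hydrolysed to a 4-hydroxycoumarin.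

**Step 7**
Reactants: 15 2-[4-(tert-butyldimethylsilyloxy)phenoxy]-8-(3-methylbut-2-enyl)-5,7-bis(triisopropylsilyloxy)chromen-4-one
Product: 16 Epimedonin G, 5,7-dihydroxy-2-(4-hydroxyphenoxy)-8-(3-methylbut-2-enyl)chromen-4-one
Conditions: Bu4NF (3.5 equiv), AcOH (3.5 equiv), THF, 0 °C to rt
Reagents that add atoms: none
Why: Fluoride-induced cleavage of aryl silyl ethers is fast at 0 °C, and the acetic acid buffer keeps the liberated phenols protonated so that no phenoxide attacks the C2 aryloxy group, a vinylogous carbonate, and the prenyl group is left alone.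

**Compound list**

1 | 2,4,6-trihydroxyacetophenone | CC(=O)c1c(O)cc(O)cc1O | starting material
2 | 1-bromo-3-methylbut-2-ene (prenyl bromide) | CC(C)=CCBr | starting material
3 | 1-[2,4,6-trihydroxy-3-(3-methylbut-2-enyl)phenyl]ethanone | CC(=O)c1c(O)cc(O)c(CC=C(C)C)c1O | intermediate
4 | triisopropylsilyl chloride | CC(C)[Si](Cl)(C(C)C)C(C)C | starting material
5 | 1-[2-hydroxy-3-(3-methylbut-2-enyl)-4,6-bis(triisopropylsilyloxy)phenyl]ethanone | CC(=O)c1c(O[Si](C(C)C)(C(C)C)C(C)C)cc(O[Si](C(C)C)(C(C)C)C(C)C)c(CC=C(C)C)c1O | intermediate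
6 | 4-hydroxybenzoic acid | O=C(O)c1ccc(O)cc1 | starting material
7 | tert-butyldimethylsilyl chloride | CC(C)(C)[Si](C)(C)Cl | starting material
8 | tert-butyldimethylsilyl 4-(tert-butyldimethylsilyloxy)benzoate | CC(C)(C)[Si](C)(C)OC(=O)c1ccc(O[Si](C)(C)C(C)(C)C)cc1 | intermediate
9 | oxalyl chloride | O=C(Cl)C(=O)Cl | starting material
10 | 4-(tert-butyldimethylsilyloxy)benzoyl chloride | CC(C)(C)[Si](C)(C)Oc1ccc(C(=O)Cl)cc1 | intermediate
11 | 1-[2-hydroxy-3-(3-methylbut-2-enyl)-4,6-bis(triisopropylsilyloxy)phenyl]-3-[4-(tert-butyldimethylsilyloxy)phenyl]propane-1,3-dione | CC(C)=CCc1c(O)c(C(=O)CC(=O)c2ccc(O[Si](C)(C)C(C)(C)C)cc2)c(O[Si](C(C)C)(C(C)C)C(C)C)cc1O[Si](C(C)C)(C(C)C)C(C)C | intermediate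
12 | hydrogen peroxide | OO | starting material
13 | 2-hydroxy-2-[4-(tert-butyldimethylsilyloxy)phenyl]-8-(3-methylbut-2-enyl)-5,7-bis(triisopropylsilyloxy)chroman-4-one (racemic hemiketal) | CC(C)=CCc1c(O[Si](C(C)C)(C(C)C)C(C)C)cc(O[Si](C(C)C)(C(C)C)C(C)C)c2C(=O)CC(O)(c3ccc(O[Si](C)(C)C(C)(C)C)cc3)Oc12 | intermediate
14 | 2-hydroperoxy-2-[4-(tert-butyldimethylsilyloxy)phenyl]-8-(3-methylbut-2-enyl)-5,7-bis(triisopropylsilyloxy)chroman-4-one (racemic) | CC(C)=CCc1c(O[Si](C(C)C)(C(C)C)C(C)C)cc(O[Si](C(C)C)(C(C)C)C(C)C)c2C(=O)CC(OO)(c3ccc(O[Si](C)(C)C(C)(C)C)cc3)Oc12 | intermediate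
15 | 2-[4-(tert-butyldimethylsilyloxy)phenoxy]-8-(3-methylbut-2-enyl)-5,7-bis(triisopropylsilyloxy)chromen-4-one | CC(C)=CCc1c(O[Si](C(C)C)(C(C)C)C(C)C)cc(O[Si](C(C)C)(C(C)C)C(C)C)c2c(=O)cc(Oc3ccc(O[Si](C)(C)C(C)(C)C)cc3)oc12 | intermediate
16 | Epimedonin G, 5,7-dihydroxy-2-(4-hydroxyphenoxy)-8-(3-methylbut-2-enyl)chromen-4-one | CC(C)=CCc1c(O)cc(O)c2c(=O)cc(Oc3ccc(O)cc3)oc12 | target

**Step count and risks**

Total step count: 7. Longest linear sequence: 5 steps (1 → 3 → 5 → 11 → 15 → 16; the ring B branch 6 → 8 → 10 → 11 → 15 → 16 is equally long).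

Steps most likely to fail:

1. Step 6 (proposed new method). Acid-induced loss of water from hemiketal 13 to the flavone, which is a dead end under these mild conditions, may outrun capture by H2O2. Hydroperoxide 14 may also ionise back instead of rearranging, or water set free may hydrolyse the product at C2. The fallback uses known chemistry, sets out from 5 and comes back at 15.
   - Ketone 5 would be condensed with CS2 (KOt-Bu, THF) in a Claisen-type reaction with ring closure to 4-hydroxy-8-(3-methylbut-2-enyl)-5,7-bis(triisopropylsilyloxy)chromene-2-thione F1.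
   - S-Methylation (MeI, K2CO3, acetone) would give 2-(methylsulfanyl)-8-(3-methylbut-2-enyl)-5,7-bis(triisopropylsilyloxy)chromen-4-one F2.
   - Oxidation at sulfur only (H2O2, (NH4)6Mo7O24 cat., EtOH–THF, 0 °C), a method that spares trisubstituted alkenes, would give 2-(methylsulfonyl)-8-(3-methylbut-2-enyl)-5,7-bis(triisopropylsilyloxy)chromen-4-one F3.
   - Addition–elimination at C2 with commercial 4-(tert-butyldimethylsilyloxy)phenol (CC(C)(C)[Si](C)(C)Oc1ccc(O)cc1; K2CO3, acetone) would displace the sulfinate and deliver 15, which rejoins the route before step 7.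

2. Step 5. Acylation at the phenoxide oxygen or twofold acylation may compete with clean C-acylation of the dianion. The fallback sets out from 5 and 10 and comes back at 11.
   - The phenol would be acylated on purpose (NaH, THF, 0 °C; then 10) to the isolated ester 2-acetyl-6-(3-methylbut-2-enyl)-3,5-bis(triisopropylsilyloxy)phenyl 4-(tert-butyldimethylsilyloxy)benzoate F4.
   - The aroyl group would then be moved to carbon by an intramolecular Baker–Venkataraman rearrangement (KOt-Bu, THF, 0 °C), in which acyl transfer through a six-membered transition state is faster than any intermolecular side reaction, giving 11.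

3. Step 2. Poor site selectivity between the two hydroxyls ortho to the acetyl group would carry a regioisomer forward that closes to the 6-prenyl series. The fallback sets out from 1, bypasses step 1 as well, and comes back at 5.
   - Phloroacetophenone would be silylated while the two ortho hydroxyls are still equivalent (4, imidazole, DMF) to 1-[2-hydroxy-4,6-bis(triisopropylsilyloxy)phenyl]ethanone F5.
   - The remaining phenol would be converted with methyl 2-methylbut-3-en-2-yl carbonate (COC(=O)OC(C)(C)C=C) and Pd(PPh3)4 in THF (Tsuji–Trost O-allylation at the tertiary terminus) into 1-[2-(2-methylbut-3-en-2-yloxy)-4,6-bis(triisopropylsilyloxy)phenyl]ethanone F6.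
   - An aromatic Claisen rearrangement (toluene, about 110 °C) would deliver the allyl unit, inverted to the prenyl form, to the only free ortho carbon. This gives 5 with the free hydroxyl necessarily next to the prenyl group.

**Further compounds**

F1 | step 6 | 4-hydroxy-8-(3-methylbut-2-enyl)-5,7-bis(triisopropylsilyloxy)chromene-2-thione | CC(C)=CCc1c(O[Si](C(C)C)(C(C)C)C(C)C)cc(O[Si](C(C)C)(C(C)C)C(C)C)c2c(O)cc(=S)oc12
F2 | step 6 | 2-(methylsulfanyl)-8-(3-methylbut-2-enyl)-5,7-bis(triisopropylsilyloxy)chromen-4-one | CSc1cc(=O)c2c(O[Si](C(C)C)(C(C)C)C(C)C)cc(O[Si](C(C)C)(C(C)C)C(C)C)c(CC=C(C)C)c2o1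
F3 | step 6 | 2-(methylsulfonyl)-8-(3-methylbut-2-enyl)-5,7-bis(triisopropylsilyloxy)chromen-4-one | CS(=O)(=O)c1cc(=O)c2c(O[Si](C(C)C)(C(C)C)C(C)C)cc(O[Si](C(C)C)(C(C)C)C(C)C)c(CC=C(C)C)c2o1
F4 | step 5 | 2-acetyl-6-(3-methylbut-2-enyl)-3,5-bis(triisopropylsilyloxy)phenyl 4-(tert-butyldimethylsilyloxy)benzoate | CC(=O)c1c(O[Si](C(C)C)(C(C)C)C(C)C)cc(O[Si](C(C)C)(C(C)C)C(C)C)c(CC=C(C)C)c1OC(=O)c1ccc(O[Si](C)(C)C(C)(C)C)cc1
F5 | step 2 | 1-[2-hydroxy-4,6-bis(triisopropylsilyloxy)phenyl]ethanone | CC(=O)c1c(O)cc(O[Si](C(C)C)(C(C)C)C(C)C)cc1O[Si](C(C)C)(C(C)C)C(C)C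
F6 | step 2 | 1-[2-(2-methylbut-3-en-2-yloxy)-4,6-bis(triisopropylsilyloxy)phenyl]ethanone | CC(=O)c1c(OC(C)(C)C=C)cc(O[Si](C(C)C)(C(C)C)C(C)C)cc1O[Si](C(C)C)(C(C)C)C(C)C
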